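The constants used here are assumed; no experiment stands behind them.

You must decide first whether to charge everything at once or dose one reactant, so reckon what dosing costs.

    substrate + coupling partner + product → 2 product (k1 = 43 M⁻² s⁻¹)
    substrate + coupling partner → product (k2 = 0.048 M⁻¹ s⁻¹)

| setting | Wednesday's | Friday's | Monday's | Saturday's |
|---|---|---|---|---|
| substrate | 0.10 M (fed, over 12.0 s) | 0.10 M | 0.10 M | 0.10 M |
| coupling partner | 0.150 M | 0.150 M (fed, over 12.0 s) | 0.150 M | 0.150 M |
| time | 12 s | 12 s |  | 12 s |
| remark | all but substrate at the start; substrate goes in evenly over 12.0 s, the run ends at 12 s | all but coupling partner at the start; coupling partner goes in evenly over 12.0 s, the run ends at 12 s | one stirred flow tank at steady state, fed with the mixture as stated, mean residence time 12 s | a closed flask charged with all of it at once and left for 12 s |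

- the set-up with the highest amount of product at the outlet or at the end, in percent of the substrate put in ("none" if the first two lie within 2 percentage points) (Wednesday's / Friday's / Monday's / Saturday's / none)
- amount of product at the outlet or at the end, in percent of the substrate put in, Wednesday's
- amount of product at the outlet or at the end, in percent of the substrate put in, Friday's
- amount of product at the outlet or at the end, in percent of the substrate put in, Monday's
- amount of product at the outlet or at the end, in percent of the substrate put in, Saturday's

- the stated concentrations are those of everything mixed, before any reaction; amounts are the same in each set-up
- the feed brings no volume worth counting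
- run time (Wednesday's): 12 s

- Write p for the product as a fraction of the substrate charge, and a and b for substrate and coupling partner as fractions of their charges. Step 1 has product on its left beside the two reactants of step 2, so this is autocatalysis with step 2 as the seed, s = k2/(k1·cA) = 1.12%, and p + s grows in proportion to itself, with the rate coefficient k1·cA·cB·a·b.
- Freeze a and b at what has been put in, ignoring consumption. Then p + s = s·e^N, where N, the gain number, is k1·cA·cB times the time integral of a·b.
- In Wednesday's flask b stays at one and a climbs evenly from zero to one, so N = 3.87. Friday's flask swaps a and b and has the same N.
- In Saturday's flask a and b both start at one, so N = 7.74, and dosing keeps just half of the exponent.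
- Frozen, Saturday's flask reckons to 25.6 charges of product, which is impossible, so the frozen reckoning fails for Saturday's flask and consumption must be counted there.
- Wednesday's flask reckons to 52.4%. Consumption lowers a and b, so I take that as an upper mark.
- N grows with the square of the time, so at 6.00 s Wednesday's N is 0.967, a quarter of its final value, giving p = 1.82%.
- The forecast chose Saturday's, with 28.3%, 28.6%, 74.7% and 82% for Wednesday's, Friday's, Monday's and Saturday's, in its words: “Batch wins clearly.”
- The simulation gives 28.5%, 28.9%, 74.7% and 81.9% in that order, so Saturday's is highest. Wednesday's flask holds 1.75% of product at 6.00 s and ends below the mark.
- Now take the neighbour of Wednesday's flask, dosed the same way but with 0.090 M of coupling partner, which is 0.900 equiv. The same reckoning gives N = 2.32, lower than Wednesday's, and an upper mark of 10.3%. The neighbour ends 1.7 percentage points under that mark, with 8.60% of product.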